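**Retrosynthetic overview**

- Target 25 comes from acid 24 by O-methylation. Acid 24 comes from triol 23 by ortho-carboxylation at C1, the only unsubstituted carbon of the resorcinol ring, so the ester carbon is put on last.
- The strategy rests on the benzoate ring: C1 CO2Me, C2 OH, C3 prenyl, C4 OH, C5 prenyl, C6 4-hydroxyphenethyl. Its C2(O)–C3(prenyl)–C4(O) triad is cut into siloxyalkyne 17 (C2, C3) and the carbonyl carbon of cyclobutenone 11 (C4). The other three ring carbons of 11 become C5, C6 and C1–H.
- Cyclobutenone 11 comes from ethoxycyclobutenone 5 and alkyllithium 9 (from tyrosol 6) by addition and acid transposition. Compound 5 comes from prenylketene 4 (from acid 1) and ethoxyacetylene 3 by [2+2] cycloaddition.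
- Siloxyalkyne 17 comes from enyne 14 (prenyl bromide 12 plus ethynylmagnesium bromide 13) by acetylide oxidation to the ynolate and O-silylation.
- Ring order: the four-membered ring is made in step 2 and carried to step 8, where it is converted into the pentasubstituted benzene ring. The 4-hydroxyphenyl ring is bought with tyrosol.

Key step: step 8

Assumption: compounds 5, 10 and 11 are racemic (10 a diastereomer mixture), which is immaterial because these centres become sp2 carbons by step 8 and the target is achiral; 5-methylhex-4-enoic acid, ethoxyacetylene and ethynylmagnesium bromide (THF solution) are taken as purchasable.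

**Route**

Step 1
Reactants: 1 5-methylhex-4-enoic acid
Product: 2 5-methylhex-4-enoyl chloride
Conditions: (COCl)2 (1.2 equiv), DMF (cat.), CH2Cl2, 0 °C to rt; volatiles removed, used crude
Reagents that add atoms: oxalyl chloride, ClC(=O)C(=O)Cl
Why: Vilsmeier-type activation with oxalyl chloride and catalytic DMF should convert the acid into the acyl chloride under mild conditions that leave the trisubstituted alkene untouched.

Step 2
Reactants: 2 5-methylhex-4-enoyl chloride; 3 ethoxyacetylene
Product: 5 racemic 3-ethoxy-4-(3-methylbut-2-enyl)cyclobut-2-en-1-one, via prenylketene 4 (not isolated)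
Conditions: 3 (2.5 equiv), Et3N (1.2 equiv), Et2O, rt to 35 °C; 2 added slowly by syringe pump
Reagents that add atoms: none
Why: Dehydrochlorination of 2 by Et3N gives aldoketene 4, which should undergo the regioselective [2+2] ketene–ynol ether cycloaddition with excess 3 (the unsubstituted nucleophilic alkyne carbon bonding to the ketene carbonyl carbon), placing the prenyl group at C4 as a racemic stereocentre that is lost later.

Step 3
Reactants: 6 tyrosol
Product: 7 4-(2-iodoethyl)phenol
Conditions: PPh3 (1.2 equiv), iodine (1.2 equiv), imidazole (1.3 equiv), CH2Cl2, 0 °C to rt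
Reagents that add atoms: iodine, [I][I]
Why: Appel-type iodination should substitute only the primary alcohol by SN2, since the phenolic oxygen sits on an sp2 carbon and cannot be displaced.

Step 4
Reactants: 7 4-(2-iodoethyl)phenol
Product: 8 [4-(2-iodoethyl)phenoxy]triisopropylsilane
Conditions: i-Pr3SiCl (1.1 equiv), imidazole (2 equiv), CH2Cl2, 0 °C to rt
Reagents that add atoms: triisopropylsilyl chloride, CC(C)[Si](Cl)(C(C)C)C(C)C
Why: Imidazole-mediated silylation of a phenol is standard, and the bulky triisopropylsilyl ether should withstand t-BuLi at −78 °C, brief dilute acid and heating to 110 °C.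

Step 5
Reactants: 8 [4-(2-iodoethyl)phenoxy]triisopropylsilane; 5 racemic 3-ethoxy-4-(3-methylbut-2-enyl)cyclobut-2-en-1-one
Product: 11 racemic 4-(3-methylbut-2-enyl)-3-{2-[4-(triisopropylsilyloxy)phenyl]ethyl}cyclobut-2-en-1-one, via alkyllithium 9 (not isolated), via cyclobutenol adduct 10 (not isolated)
Conditions: 8 (1.2 equiv), t-BuLi (2.4 equiv), Et2O–pentane, −78 °C; 5 in Et2O, −78 °C; then 1 M aq HCl, THF, 0 °C
Reagents that add atoms: water, O
Why: Lithium–iodine exchange gives alkyllithium 9, which should add 1,2 to the vinylogous ester carbonyl of 5, and dilute acid then converts carbinol 10 by enol ether hydrolysis and loss of the tertiary hydroxyl (1,3-carbonyl transposition) into the 3-substituted cyclobutenone; conjugate addition–elimination would converge on the same product because C4 is flanked by both C1 and C3, and C4 stays a racemic stereocentre.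

Step 6
Reactants: 12 prenyl bromide (1-bromo-3-methylbut-2-ene); 13 ethynylmagnesium bromide
Product: 14 5-methylhex-4-en-1-yne
Conditions: 13 (3 equiv, 0.5 M in THF), CuCl (5 mol %), THF, 0 °C to rt; fractional distillation
Reagents that add atoms: none
Why: CuCl-catalysed coupling of an alkynyl Grignard reagent with an allylic bromide should give the skipped 1,4-enyne, attack at the unhindered primary carbon of prenyl bromide being favoured and the excess of 13 suppressing double alkylation.

Step 7
Reactants: 14 5-methylhex-4-en-1-yne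
Product: 17 triisopropyl(5-methylhex-4-en-1-ynyloxy)silane, via lithium acetylide 15 (not isolated), via lithium ynolate 16 (not isolated)
Conditions: n-BuLi (1.0 equiv), THF, −78 °C; LiOOt-Bu [from t-BuOOH and LiN(SiMe3)2, THF, −78 °C], −78 to 0 °C; i-Pr3SiOTf (1.1 equiv), −78 to 0 °C; Et3N-deactivated silica
Reagents that add atoms: tert-butyl hydroperoxide, CC(C)(C)OO; triisopropylsilyl trifluoromethanesulfonate, CC(C)[Si](OS(=O)(=O)C(F)(F)F)(C(C)C)C(C)C
Why: Oxidation of lithium acetylide 15 by lithium tert-butyl peroxide (Julia ynolate synthesis) should give ynolate 16, which the bulky silyl triflate traps on oxygen to give the siloxyalkyne in preference to the C-silylated ketene.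

Step 8
Reactants: 11 racemic 4-(3-methylbut-2-enyl)-3-{2-[4-(triisopropylsilyloxy)phenyl]ethyl}cyclobut-2-en-1-one; 17 triisopropyl(5-methylhex-4-en-1-ynyloxy)silane
Product: 22 2,6-bis(3-methylbut-2-enyl)-3-(triisopropylsilyloxy)-5-{2-[4-(triisopropylsilyloxy)phenyl]ethyl}phenol, via vinylketene 18 (not isolated), via vinylcyclobutenone 19 (not isolated), via dienylketene 20 (not isolated), via cyclohexadienone 21 (not isolated)
Conditions: 11 (1.0 equiv), 17 (1.5 equiv), toluene (0.4 M), 80 °C then 110 °C, argon
Reagents that add atoms: none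
Why: This is a Danheiser benzannulation: thermal 4π electrocyclic opening of 11, with the prenyl group rotating outward, gives (E)-vinylketene 18, whose ketene C=C should undergo [2+2] cycloaddition with ynol ether 17 to give vinylcyclobutenone 19. A second 4π opening of 19 gives dienylketene 20, which closes the six-membered carbocycle by thermal disrotatory 6π electrocyclization (bond between the ketene carbon and the prenyl-bearing diene terminus, target C4–C5) to cyclohexadienone 21, and enolization gives phenol 22. The closest known reaction type is the cyclobutenone–siloxyalkyne benzannulation that gives resorcinol monosilyl ethers. No stereocentre is formed, and the single stereocentre of racemic 11 becomes an aromatic carbon. The one selectivity needed is the orientation of the [2+2], and the polarization of the ynol ether secures it: its nucleophilic prenyl-bearing carbon bonds to the electrophilic ketene carbonyl carbon (target C3–C4) and its oxygen-bearing carbon to the ketene α-carbon (target C1–C2), which puts the silyl ether on C2, the free hydroxyl on C4 and hydrogen on C1. Outward rotation of the prenyl group also keeps its allylic CH2 away from the ketene, so a 1,5-hydrogen shift should not compete.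

Step 9
Reactants: 22 2,6-bis(3-methylbut-2-enyl)-3-(triisopropylsilyloxy)-5-{2-[4-(triisopropylsilyloxy)phenyl]ethyl}phenol
Product: 23 5-[2-(4-hydroxyphenyl)ethyl]-2,4-bis(3-methylbut-2-enyl)benzene-1,3-diol
Conditions: Bu4NF (2.5 equiv), AcOH (2.5 equiv), THF, 0 °C, argon
Reagents that add atoms: none
Why: Fluoride should cleave both aryl silyl ethers through Si–F bond formation, and the acetic acid buffer keeps the electron-rich resorcinol from standing as an air-sensitive phenoxide.

Step 10
Reactants: 23 5-[2-(4-hydroxyphenyl)ethyl]-2,4-bis(3-methylbut-2-enyl)benzene-1,3-diol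
Product: 24 2,4-dihydroxy-6-[2-(4-hydroxyphenyl)ethyl]-3,5-bis(3-methylbut-2-enyl)benzoic acid
Conditions: MeOMgOCO2Me (2 M in DMF, 15 equiv), 120 °C, argon sweep; then cold 1 M aq HCl, 0 °C, rapid extraction
Reagents that add atoms: methyl magnesium carbonate, CO[Mg]OC(=O)OC
Why: In this Stiles carboxylation the magnesium phenoxide of the resorcinol ring should be carboxylated at C1, its only unsubstituted carbon and ortho to the C2 hydroxyl, and held as a magnesium salicylate chelate, whereas the isolated 4-alkylphenol ring is not activated enough to react.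

Step 11
Reactants: 24 2,4-dihydroxy-6-[2-(4-hydroxyphenyl)ethyl]-3,5-bis(3-methylbut-2-enyl)benzoic acid
Product: 25 methyl 2,4-dihydroxy-6-[2-(4-hydroxyphenyl)ethyl]-3,5-bis(3-methylbut-2-enyl)benzoate
Conditions: MeI (1.2 equiv), KHCO3 (1.5 equiv), DMF, rt
Reagents that add atoms: iodomethane, CI
Why: Bicarbonate should deprotonate only the carboxylic acid, and SN2 O-alkylation of the carboxylate by iodomethane then gives the methyl ester while the three phenols stay free.

**Compound list**

1 | 5-methylhex-4-enoic acid | CC(C)=CCCC(=O)O | starting material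
2 | 5-methylhex-4-enoyl chloride | CC(C)=CCCC(=O)Cl | intermediate
3 | ethoxyacetylene | CCOC#C | starting material
4 | prenylketene, 5-methylhexa-1,4-dien-1-one (not isolated) | CC(C)=CCC=C=O | intermediate
5 | racemic 3-ethoxy-4-(3-methylbut-2-enyl)cyclobut-2-en-1-one | CCOC1=CC(=O)C1CC=C(C)C | intermediate
6 | tyrosol, 2-(4-hydroxyphenyl)ethanol | OCCc1ccc(O)cc1 | starting material
7 | 4-(2-iodoethyl)phenol | Oc1ccc(CCI)cc1 | intermediate
8 | [4-(2-iodoethyl)phenoxy]triisopropylsilane | CC(C)[Si](Oc1ccc(CCI)cc1)(C(C)C)C(C)C | intermediate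
9 | 2-[4-(triisopropylsilyloxy)phenyl]ethyllithium (not isolated) | [Li]CCc1ccc(O[Si](C(C)C)(C(C)C)C(C)C)cc1 | intermediate
10 | 3-ethoxy-4-(3-methylbut-2-enyl)-1-{2-[4-(triisopropylsilyloxy)phenyl]ethyl}cyclobut-2-en-1-ol, racemic diastereomer mixture, formed as its lithium alkoxide (not isolated) | CCOC1=CC(O)(CCc2ccc(O[Si](C(C)C)(C(C)C)C(C)C)cc2)C1CC=C(C)C | intermediate
11 | racemic 4-(3-methylbut-2-enyl)-3-{2-[4-(triisopropylsilyloxy)phenyl]ethyl}cyclobut-2-en-1-one | O=C1C=C(CCc2ccc(O[Si](C(C)C)(C(C)C)C(C)C)cc2)C1CC=C(C)C | intermediate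
12 | prenyl bromide, 1-bromo-3-methylbut-2-ene | CC(C)=CCBr | starting material
13 | ethynylmagnesium bromide | C#C[Mg]Br | starting material
14 | 5-methylhex-4-en-1-yne | CC(C)=CCC#C | intermediate
15 | (5-methylhex-4-en-1-ynyl)lithium (not isolated) | CC(C)=CCC#C[Li] | intermediate
16 | lithium 5-methylhex-4-en-1-yn-1-olate (not isolated) | CC(C)=CCC#CO[Li] | intermediate
17 | triisopropyl(5-methylhex-4-en-1-ynyloxy)silane | CC(C)=CCC#CO[Si](C(C)C)(C(C)C)C(C)C | intermediate
18 | (E)-vinylketene, (3E)-7-methyl-3-{2-[4-(triisopropylsilyloxy)phenyl]ethyl}octa-1,3,6-trien-1-one (not isolated) | O=C=C/C(CCc1ccc(O[Si](C(C)C)(C(C)C)C(C)C)cc1)=C/CC=C(C)C | intermediate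
19 | vinylcyclobutenone, racemic 2-(3-methylbut-2-enyl)-3-(triisopropylsilyloxy)-4-[(E)-alkenyl]cyclobut-2-en-1-one, the alkenyl group being 6-methyl-1-[4-(triisopropylsilyloxy)phenyl]hepta-3,6-dien-3-yl in its 3,5-diene form as drawn (not isolated) | O=C1C(CC=C(C)C)=C(O[Si](C(C)C)(C(C)C)C(C)C)C1/C(CCc1ccc(O[Si](C(C)C)(C(C)C)C(C)C)cc1)=C/CC=C(C)C | intermediate
20 | dienylketene, 2-(3-methylbut-2-enyl)-3-(triisopropylsilyloxy)-5-{2-[4-(triisopropylsilyloxy)phenyl]ethyl}-9-methyldeca-1,3,5,8-tetraen-1-one with the ketene and the terminal alkene cis across C3=C4 (not isolated) | O=C=C(CC=C(C)C)/C(O[Si](C(C)C)(C(C)C)C(C)C)=C\C(CCc1ccc(O[Si](C(C)C)(C(C)C)C(C)C)cc1)=C\CC=C(C)C | intermediate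
21 | racemic 2,6-bis(3-methylbut-2-enyl)-3-(triisopropylsilyloxy)-5-{2-[4-(triisopropylsilyloxy)phenyl]ethyl}cyclohexa-2,4-dien-1-one (not isolated) | O=C1C(CC=C(C)C)=C(O[Si](C(C)C)(C(C)C)C(C)C)C=C(CCc2ccc(O[Si](C(C)C)(C(C)C)C(C)C)cc2)C1CC=C(C)C | intermediate
22 | 2,6-bis(3-methylbut-2-enyl)-3-(triisopropylsilyloxy)-5-{2-[4-(triisopropylsilyloxy)phenyl]ethyl}phenol | CC(C)=CCc1c(O)c(CC=C(C)C)c(CCc2ccc(O[Si](C(C)C)(C(C)C)C(C)C)cc2)cc1O[Si](C(C)C)(C(C)C)C(C)C | intermediate
23 | 5-[2-(4-hydroxyphenyl)ethyl]-2,4-bis(3-methylbut-2-enyl)benzene-1,3-diol | CC(C)=CCc1c(O)c(CC=C(C)C)c(CCc2ccc(O)cc2)cc1O | intermediate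
24 | 2,4-dihydroxy-6-[2-(4-hydroxyphenyl)ethyl]-3,5-bis(3-methylbut-2-enyl)benzoic acid | CC(C)=CCc1c(O)c(CC=C(C)C)c(CCc2ccc(O)cc2)c(C(=O)O)c1O | intermediate
25 | methyl 2,4-dihydroxy-6-[2-(4-hydroxyphenyl)ethyl]-3,5-bis(3-methylbut-2-enyl)benzoate | COC(=O)c1c(O)c(CC=C(C)C)c(O)c(CC=C(C)C)c1CCc1ccc(O)cc1 | target

**Step count**

Total steps: 11. Longest linear sequence: 7 steps (1, 2, 5, 8, 9, 10, 11 from acid 1; equally 3, 4, 5, 8, 9, 10, 11 from tyrosol 6).

**Steps most likely to fail**

Step 8 (key step). The siloxyalkyne may be consumed before vinylketene 18 is trapped, either by thermal 1,3-silyl shift to a silylketene or by protonation by the phenol as it forms, and the sequence may stall at vinylcyclobutenone 19. The fallback sets out from cyclobutenone 11 and prenyl bromide 12 and delivers the two alkyne carbons as a methyl ynol ether, which cannot undergo silyl migration. Chloroacetaldehyde dimethyl acetal and NaNH2 in liquid NH3 would give sodium methoxyacetylide F1, alkylated in the same flask with 12 to 1-methoxy-5-methylhex-4-en-1-yne F2. Heating F2 with 11 in toluene (80 °C, then 150 °C) should give, by the same pericyclic sequence, 3-methoxy-2,6-bis(3-methylbut-2-enyl)-5-{2-[4-(triisopropylsilyloxy)phenyl]ethyl}phenol F3. Bu4NF would remove the silyl group to give 5-[2-(4-hydroxyphenyl)ethyl]-3-methoxy-2,6-bis(3-methylbut-2-enyl)phenol F4. Excess MeMgI at 160 °C, a classical dealkylation of resorcinol methyl ethers that tolerates isolated alkenes, would cleave the methyl ether, and the route is rejoined at triol 23.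

Step 2. Dimerization of the aldoketene and its reaction with amine-derived species may outrun the cycloaddition. The fallback sets out from prenyl bromide 12 and ethoxyacetylene 3 and generates the same ketene without base or chloride. tert-Butoxyacetylene would be deprotonated with n-BuLi (THF, −78 °C) to lithium tert-butoxyacetylide F5 and alkylated with 12 (THF–DMPU) to 1-tert-butoxy-5-methylhex-4-en-1-yne F6. Slow addition of F6 to excess 3 in toluene at 75–80 °C should cause retro-ene loss of isobutene to give prenylketene 4, which cycloadds to 3, and the route is rejoined at ethoxycyclobutenone 5.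

Step 10. Carboxylation at the crowded C1 is reversible and may not go to completion, and the β-resorcylic acid may decarboxylate during acidic work-up. The fallback sets out from triol 23 and introduces C1 irreversibly at the aldehyde oxidation level. Magnesium-mediated ortho-formylation (MgCl2, Et3N, paraformaldehyde kept near stoichiometric so that the more nucleophilic resorcinol ring reacts first, MeCN, reflux) should give 2,4-dihydroxy-6-[2-(4-hydroxyphenyl)ethyl]-3,5-bis(3-methylbut-2-enyl)benzaldehyde F7, which can be purified. Oxidation with Ag2O in aqueous NaOH–EtOH at rt, which leaves the prenyl alkenes alone, followed by cold acidification to pH 4, rejoins the route at acid 24, which is methylated at once.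

**Further compounds**

F1 | step 8 | sodium methoxyacetylide | COC#C[Na]
F2 | step 8 | 1-methoxy-5-methylhex-4-en-1-yne | COC#CCC=C(C)C
F3 | step 8 | 3-methoxy-2,6-bis(3-methylbut-2-enyl)-5-{2-[4-(triisopropylsilyloxy)phenyl]ethyl}phenol | COc1cc(CCc2ccc(O[Si](C(C)C)(C(C)C)C(C)C)cc2)c(CC=C(C)C)c(O)c1CC=C(C)C
F4 | step 8 | 5-[2-(4-hydroxyphenyl)ethyl]-3-methoxy-2,6-bis(3-methylbut-2-enyl)phenol | COc1cc(CCc2ccc(O)cc2)c(CC=C(C)C)c(O)c1CC=C(C)C
F5 | step 2 | lithium tert-butoxyacetylide | CC(C)(C)OC#C[Li]
F6 | step 2 | 1-tert-butoxy-5-methylhex-4-en-1-yne | CC(C)=CCC#COC(C)(C)C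
F7 | step 10 | 2,4-dihydroxy-6-[2-(4-hydroxyphenyl)ethyl]-3,5-bis(3-methylbut-2-enyl)benzaldehyde | O=Cc1c(O)c(CC=C(C)C)c(O)c(CC=C(C)C)c1CCc1ccc(O)cc1
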